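## Analysis of the target

Target 25 is a diester in which (2E,6E)-2,6-dimethylocta-2,6-dienedioic acid links two identical amino alcohol units through their C6 oxygens. One carboxyl end is a 2-methyl-2-enoate and the other a 3-methyl-2-enoate, so the molecule has no symmetry element, but both ester bonds are of the same kind. Each alcohol unit is a cis-fused octahydrocyclopenta[c]pyridine (piperidine ring N2/C1/C3/C4/C4a/C7a, cyclopentane ring C4a/C5/C6/C7/C7a) with an N-methyl group and five contiguous stereocentres, (4S,4aR,6S,7R,7aS). H4, H4a and H7a lie on one face; the C7 methyl is trans to the C7a–C1 bond, and the C6 oxygen is cis to the C7 methyl, on the convex face of the bicycle. Sensitive features are the basic tertiary amines, the two conjugated (E)-alkenes (geometry, deconjugation, conjugate addition) and the hindered secondary ester linkages, which can eliminate. The difficulties are ten stereocentres that must be homochiral across both halves, a C6 oxygen on the face from which a hydride would normally attack a C6 ketone, and the C4–C4a bond, which joins a methyl-bearing carbon to a ring-fusion carbon with no polar handle between them. The strategy rests on two relations: C4 carries a one-carbon branch and is joined to N2 through C3, so N2–C3–C4(=CH2) can be read as an N-propargyl group; and C4a is β to the C6 oxygen, so it can be the β-carbon of a cyclopent-2-enone. Both carbons are then electrophilic by natural polarity, and the C4–C4a bond is made by a nickel-mediated reductive coupling of alkyne and enone that closes the piperidine ring.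

## Retrosynthetic reasoning

**Ester bonds.** The two C6–O bonds of 25 are cut, giving two equivalents of amino alcohol 19 and diacid 24. The cut is made at the alkyl–oxygen bond and not at the acyl–oxygen bond because 19 is the C6 epimer (6R, hydroxyl on the concave face) that hydride reduction of a C6 ketone should deliver. A Mitsunobu esterification then has to invert C6 twice over, once for each carboxyl group. Joining the halves last keeps the route convergent and keeps the sensitive dienoate out of all reductive steps.

**Diacid.** 24 is traced back through dialdehyde 23, diol 22 and hydroxy acetate 21 to 20. No C–C bond is cut: 20 already holds the carbon chain and the (E)-alkene next to the acetate, and the second (E)-alkene geometry is fixed when the allylic methyl group trans to the chain is oxidized. Only the oxidation levels at the two chain ends change.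

**N-methyl, C6 hydroxyl and C4 methyl.** 19 is simplified to keto carbamate 17: one hydride reduction should turn the methyl carbamate into the N-methyl group and the ketone into the alcohol. The C4–H bond of 17 is then removed to give the exocyclic alkene 16. On the cis-fused bicycle the alkene has one open (convex) face, so hydrogenation should set C4 after the ring system exists.

**C4–C4a (key disconnection).** Cutting C4–C4a in 16 opens the piperidine ring and gives enone 14, in which C4 is the internal carbon of an N-propargyl group and C4a the β-carbon of the cyclopentenone. Any other piperidine bond would need a polar pairing that the skeleton does not offer at this position. The forward reaction has to join two electrophilic π-systems reductively, put hydrogen on the alkyne terminus, and create C4a; the three-atom tether from C7a allows only the cis fusion.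

**Enone and N-propargyl group.** The C4a=C5 double bond of 14 is removed to give ketone 12, which differs from 14 only by two hydrogens; kinetic enolization is unambiguous because the other α-carbon is tertiary and flanked by two substituents. 12 comes from ketal 11, and the N–C3 bond of 11 is cut to give carbamate 9 and 10. The ketal is needed because the carbamate N–H and the ketone α-C–H are of similar acidity. Placing the enolization after the N-alkylation and the dehydrogenation last keeps the base-sensitive enone out of all basic steps.

**Nitrogen.** 9 is the ketal of keto carbamate 8, and 8 is traced to acid 5 by a Curtius rearrangement, which forms the N–C1 bond with loss of no carbon that matters. The carboxyl carbon of 5 survives as the carbamate carbonyl and ends as the N-methyl carbon of 25.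

**C7a–C1 and the first stereocentre.** 5 comes from diester 3 by hydrolysis and decarboxylation, and the bond from C7a to the malonate carbon of 3 is cut to give 1 and 2. This conjugate addition sets C7a, the one stereocentre from which C7 (by equilibration), C4a (by the tether), C4 and C6 (by the convex face) all follow. A nitroalkane as C1–N donor would be shorter on paper. The malonate is preferred because its asymmetric phase-transfer addition is an established reaction for 2-alkylcyclopent-2-enones, whereas amine-catalysed nitroalkane additions are not reliable for α-substituted enones. Acid 5 also offers a handle for enrichment by salt crystallization.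

## Alternatives that were turned down

**Alternative 1:** The C4a–C5 bond of dione A1 is cut, giving keto lactam A2, an N-methyl α-methyl unsaturated δ-lactam that carries a 3-oxobutan-2-yl group on C7a. In the forward sense an alkoxide base would form the terminal enolate of the methyl ketone, whose carbon (C5) adds to C4a (5-exo-trig) and closes the cyclopentanone; the lactam enolate is then protonated at C4 and C7 equilibrates.
- For it: no transition metal and no protecting group; the cis fusion is again dictated by the tether; A1 holds both carbonyls, so a single hydride reduction would lead to 19. After ring closure it is two steps shorter than the chosen route and is stronger on that point.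
- Against it: an α-methyl unsaturated lactam is among the weakest Michael acceptors. The cyclization must compete with aldol self-condensation of the methyl ketone and with deprotonation at C7a (allylic, γ to the lactam carbonyl), which would erase the only stereocentre A2 brings. C4 is set by enolate protonation under equilibrating base, so its configuration depends on a thermodynamic balance that cannot be predicted with confidence. A2 itself needs an enantioselective synthesis with an epimerizable side chain.
- Comparison: the chosen route gives up the shorter end game for a C–C bond formation that does not rely on the electrophilicity of an amide-conjugated alkene, and for a C4 configuration set kinetically on a rigid bicycle.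

**Alternative 2:** Three bonds of enone A3 are cut (C4a–C7a, C5–C6, C6–C7), giving the acyclic carbamate-tethered 1,7-enyne A4. In the forward sense a cobalt-mediated Pauson–Khand reaction would combine the terminal alkyne, the (E)-crotyl alkene and carbon monoxide and close both rings at once.
- For it: the largest gain in complexity per step of all four strategies; A4 is only two N-alkylations away from simple amines; the (E)-alkene transfers its geometry to the trans H7/H7a relation. On step economy it is stronger than the chosen route.
- Against it: 1,7-enynes with a 1,2-disubstituted alkene are slow Pauson–Khand substrates. C7a is set only by 1,3-induction from the propargylic stereocentre C4 across the forming ring, which is likely to be weak. C4a is not set at all: the trisubstituted enone alkene of A3 must afterwards be reduced from the face that gives the cis fusion, with the C4 methyl and the C7 methyl on opposite faces. A4 also needs an enantiopure 2-methylbut-3-ynylamine unit.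
- Comparison: the chosen route is longer but fixes C4a by the tether in the bond-forming step and sets C4 afterwards on a bicycle with one open face.

**Alternative 3:** The C1–C7a bond and the C6 carbonyl of amino ketone A5 are traced to the secondary amine A6 (a 2-methylcyclopent-2-en-1-ol with a (2S)-1-(methylamino)propan-2-yl group on the ring carbon that becomes C4a) and formaldehyde (A7). In the forward sense A6 and A7 would give an N-methyl iminium ion whose carbon is attacked by the trisubstituted alkene at C7a, closing the piperidine; the tertiary C7 cation is then discharged by a 1,2-hydride shift from the carbinol carbon, which becomes the C6 ketone.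
- For it: the N-methyl group, C1 and the ketone are all in place after one step, without protecting groups; A5 needs only one reduction to reach 19 and no hydrogenation. The end game is shorter than the chosen one.
- Against it: an unstabilized iminium ion and an unactivated alkene react only under forcing acid, where the allylic alcohol of A6 can ionize or eliminate and where amine, alcohol and A7 can form an oxazine. The C7 cation can lose a proton instead of accepting the hydride. The vicinal C4/C4a relation must be built in the flexible side chain of A6 before cyclization, which moves the stereochemical problem into the precursor.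
- Comparison: the chosen route uses a metal-mediated ring closure of a well-precedented class and leaves C4 to be set on the finished ring system.

Key step: step 8

## Route

Assumption: the sense of induction of the cinchona-derived phase-transfer catalyst in step 1 is not predicted here; both pseudoenantiomeric catalysts are available, and the one that gives the (1S) adduct 3 is used.

Step 1
Reactants: 1 2-methylcyclopent-2-en-1-one; 2 dimethyl propanedioate
Product: 3 dimethyl 2-[(1S,2R)-2-methyl-3-oxocyclopentyl]propanedioate
Conditions: 2 (excess, neat), O-allyl-N-(9-anthracenylmethyl)quinidinium bromide or its quinine-derived pseudoenantiomer (10 mol %), K2CO3 (solid, 0.2 equiv), −20 °C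
Reagents that add atoms: none
Why: Asymmetric phase-transfer Michael addition: the chiral ammonium malonate ion pair adds to one face of the β-carbon of 1 and fixes the carbon that becomes C7a; protonation and carbonate-mediated equilibration leave the α-methyl group trans. The reaction class is established for 2-alkylcyclopent-2-enones.

Step 2
Reactants: 3 dimethyl 2-[(1S,2R)-2-methyl-3-oxocyclopentyl]propanedioate
Product: 5 2-[(1R,2R)-2-methyl-3-oxocyclopentyl]acetic acid, via malonic acid 4 (not isolated)
Conditions: 6 M HCl, AcOH, reflux
Reagents that add atoms: water, O
Why: Acid hydrolysis of both esters followed by thermal decarboxylation of 4; acid is chosen because base could trigger a retro-Michael reaction and erode the new stereocentre, and any epimerization next to the ketone returns to the trans isomer. Crystallization of a chiral amine salt of 5 can raise the enantiomeric purity if needed.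

Step 3
Reactants: 5 2-[(1R,2R)-2-methyl-3-oxocyclopentyl]acetic acid
Product: 8 methyl N-{[(1S,2R)-2-methyl-3-oxocyclopentyl]methyl}carbamate, via acyl azide 6 (not isolated), via isocyanate 7 (not isolated)
Conditions: (PhO)2P(O)N3, Et3N, toluene, rt then 85 °C; then MeOH, 65 °C
Reagents that add atoms: diphenylphosphoryl azide, [N-]=[N+]=NP(=O)(Oc1ccccc1)Oc1ccccc1; methanol, CO
Why: Curtius rearrangement: 6 loses N2 with 1,2-shift of the CH2 group (no stereocentre is involved) to give 7, which methanol captures as the methyl carbamate. The ketone is inert under these conditions.

Step 4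
Reactants: 8 methyl N-{[(1S,2R)-2-methyl-3-oxocyclopentyl]methyl}carbamate
Product: 9 methyl N-{[(6R,7S)-6-methyl-1,4-dioxaspiro[4.4]nonan-7-yl]methyl}carbamate
Conditions: HOCH2CH2OH, p-TsOH (cat.), benzene, reflux (Dean–Stark)
Reagents that add atoms: ethane-1,2-diol, OCCO
Why: Acid-catalysed dioxolane formation with azeotropic removal of water masks the ketone, so that only the carbamate N–H is deprotonated in step 5; the methyl group stays trans, which is the thermodynamic arrangement.

Step 5
Reactants: 9 methyl N-{[(6R,7S)-6-methyl-1,4-dioxaspiro[4.4]nonan-7-yl]methyl}carbamate; 10 3-bromoprop-1-yne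
Product: 11 methyl N-{[(6R,7S)-6-methyl-1,4-dioxaspiro[4.4]nonan-7-yl]methyl}-N-(prop-2-yn-1-yl)carbamate
Conditions: NaH (1.1 equiv), DMF, 0 °C; then 10, 0 °C to rt
Reagents that add atoms: none
Why: SN2 N-alkylation of the sodium carbamate by the propargylic bromide; with the ketone masked there is no competing C-alkylation or aldol reaction.

Step 6
Reactants: 11 methyl N-{[(6R,7S)-6-methyl-1,4-dioxaspiro[4.4]nonan-7-yl]methyl}-N-(prop-2-yn-1-yl)carbamate
Product: 12 methyl N-{[(1S,2R)-2-methyl-3-oxocyclopentyl]methyl}-N-(prop-2-yn-1-yl)carbamate
Conditions: 1 M HCl, THF, rt
Reagents that add atoms: water, O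
Why: Acid hydrolysis of the dioxolane; carbamate and alkyne are stable to dilute aqueous acid at room temperature.

Step 7
Reactants: 12 methyl N-{[(1S,2R)-2-methyl-3-oxocyclopentyl]methyl}-N-(prop-2-yn-1-yl)carbamate
Product: 14 methyl N-{[(1S,5R)-5-methyl-4-oxocyclopent-2-en-1-yl]methyl}-N-(prop-2-yn-1-yl)carbamate, via silyl enol ether 13 (not isolated)
Conditions: Me3SiCl, LiN(SiMe3)2, THF, −78 °C (in situ trapping); then Pd(OAc)2 (1.1 equiv), MeCN, rt
Reagents that add atoms: none
Why: Saegusa–Ito oxidation: the hindered amide removes a proton from the unsubstituted α-CH2 (the other α-carbon is tertiary and flanked by two substituents) and the enolate is silylated at once to 13; divalent palladium then forms the palladium enolate, and β-hydride elimination gives the enone. The silylamide is weak enough that the alkyne C–H should not compete at −78 °C, and the methyl-bearing α-carbon is never enolized, so the trans relation is kept.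

Step 8
Reactants: 14 methyl N-{[(1S,5R)-5-methyl-4-oxocyclopent-2-en-1-yl]methyl}-N-(prop-2-yn-1-yl)carbamate
Product: 16 methyl (4aS,7R,7aS)-7-methyl-4-methylidene-6-oxooctahydro-2H-cyclopenta[c]pyridine-2-carboxylate, via ethylzinc enolate 15 (not isolated)
Conditions: Ni(cod)2 (10 mol %), PPh3 (50 mol %, premixed), Et2Zn (3 equiv), THF, 0 °C; aq. NH4Cl
Reagents that add atoms: none
Why: Zerovalent nickel binds the alkyne and the enone alkene of 14 and undergoes oxidative cyclization to a seven-membered oxanickelacycle (a nickel O-enolate), in which the internal alkyne carbon (C4) is bonded to the enone β-carbon (C4a). Transmetalation with Et2Zn gives zinc enolate 15 and an alkenyl(ethyl)nickel species; with PPh3 on nickel, β-hydride elimination of the ethyl group and C–H reductive elimination put hydrogen on the former alkyne terminus, release ethene and return zerovalent nickel. The closest known reaction type is the nickel-catalysed reductive cyclization of alkynyl enones with organozinc reagents, which includes nitrogen-tethered substrates that close six-membered rings. The piperidine closes 6-exo-dig with respect to the alkyne and exo with respect to the ring alkene. The only new stereocentre, C4a, is controlled by C7a: the three-atom tether (C1, N2, C3) can reach the β-carbon only from the face on which it is attached, so the fusion must be cis. The step needs hydrogen transfer and not ethyl transfer, which the excess of PPh3 premixed with Ni(cod)2 is meant to secure, and it needs coupling at the internal alkyne carbon, which the tether length secures. The C7 methyl is not at risk because the enolate formed is the C5–C6 enolate, which aqueous NH4Cl protonates at C5.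

Step 9
Reactants: 16 methyl (4aS,7R,7aS)-7-methyl-4-methylidene-6-oxooctahydro-2H-cyclopenta[c]pyridine-2-carboxylate
Product: 17 methyl (4S,4aR,7R,7aS)-4,7-dimethyl-6-oxooctahydro-2H-cyclopenta[c]pyridine-2-carboxylate
Conditions: H2 (1 atm), PtO2 (5 mol %), EtOAc, rt
Reagents that add atoms: none
Why: Heterogeneous syn-hydrogenation of the 1,1-disubstituted alkene; the catalyst surface should approach the convex face of the cis-fused bicycle (the face of H4a and H7a), so the new C4–H is cis to H4a and C4 becomes S. Platinum is chosen over palladium to limit migration of the double bond into the ring.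

Step 10
Reactants: 17 methyl (4S,4aR,7R,7aS)-4,7-dimethyl-6-oxooctahydro-2H-cyclopenta[c]pyridine-2-carboxylate
Product: 19 (4S,4aR,6R,7R,7aS)-2,4,7-trimethyloctahydro-1H-cyclopenta[c]pyridin-6-ol, via hydroxy carbamate 18 (not isolated)
Conditions: LiAlH4 (4 equiv), THF, −78 to 0 °C, then reflux; aq. NaOH work-up
Reagents that add atoms: none
Why: Hydride reduction in two stages: the ketone reacts first at low temperature, with hydride expected from the convex face, which is also the face small hydrides prefer next to an α-methyl group in cyclopentanones, so the hydroxyl of 18 lies on the concave face (6R), trans to the C7 methyl. At reflux the methyl carbamate is reduced to the N-methyl amine with loss of methoxide.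

Step 11
Reactants: 20 (2E)-3,7-dimethylocta-2,6-dien-1-yl acetate (geranyl acetate)
Product: 21 (2E,6E)-8-hydroxy-3,7-dimethylocta-2,6-dien-1-yl acetate
Conditions: SeO2 (0.3 equiv), t-BuOOH (3 equiv), salicylic acid (10 mol %), CH2Cl2, rt
Reagents that add atoms: tert-butyl hydroperoxide, CC(C)(C)OO
Why: Riley-type allylic oxidation (ene reaction, then [2,3]-sigmatropic shift) with catalytic SeO2 reoxidized by the hydroperoxide; the remote, electron-rich trisubstituted alkene reacts at its (E)-methyl group, while the alkene next to the acetate is deactivated. Any over-oxidation to the C8 aldehyde converges again at 23.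

Step 12
Reactants: 21 (2E,6E)-8-hydroxy-3,7-dimethylocta-2,6-dien-1-yl acetate
Product: 22 (2E,6E)-2,6-dimethylocta-2,6-diene-1,8-diol
Conditions: K2CO3 (cat.), MeOH, rt
Reagents that add atoms: none
Why: Base-catalysed transesterification removes the acetate without touching the alkenes.

Step 13
Reactants: 22 (2E,6E)-2,6-dimethylocta-2,6-diene-1,8-diol
Product: 23 (2E,6E)-2,6-dimethylocta-2,6-dienedial
Conditions: PhI(OAc)2 (2.4 equiv), TEMPO (2,2,6,6-tetramethylpiperidin-1-oxyl, 10 mol %), CH2Cl2, rt
Reagents that add atoms: none
Why: Oxoammonium-mediated oxidation of both primary allylic alcohols to the enals; these neutral conditions are known to keep the geometry of trisubstituted allylic alcohols.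

Step 14
Reactants: 23 (2E,6E)-2,6-dimethylocta-2,6-dienedial
Product: 24 (2E,6E)-2,6-dimethylocta-2,6-dienedioic acid
Conditions: NaClO2, NaH2PO4, 2-methylbut-2-ene, t-BuOH/H2O, 0 °C to rt
Reagents that add atoms: sodium chlorite, [Na+].[O-]Cl=O
Why: Pinnick oxidation of both enals; chlorous acid oxidizes the aldehydes without touching the alkenes, and the alkene scavenger removes hypochlorous acid.

Step 15
Reactants: 19 (4S,4aR,6R,7R,7aS)-2,4,7-trimethyloctahydro-1H-cyclopenta[c]pyridin-6-ol (2.2 equiv); 24 (2E,6E)-2,6-dimethylocta-2,6-dienedioic acid
Product: 25 bis[(4S,4aR,6S,7R,7aS)-2,4,7-trimethyloctahydro-1H-cyclopenta[c]pyridin-6-yl] (2E,6E)-2,6-dimethylocta-2,6-dienedioate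
Conditions: PPh3 (2.6 equiv), diisopropyl azodicarboxylate (DIAD, 2.6 equiv), THF, 0 °C to rt
Reagents that add atoms: none
Why: Double Mitsunobu esterification: each concave hydroxyl of 19 is activated as an alkoxyphosphonium ion and displaced by a carboxylate of 24 from the open convex face with inversion, which turns 6R into the 6S configuration of 25. The conjugated acids are acidic enough for the reaction and the tertiary amine is tolerated; homochiral coupling of two units also lowers the share of the minor enantiomer in the product.

## Compound list

1 | 2-methylcyclopent-2-en-1-one | CC1=CCCC1=O | starting material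
2 | dimethyl propanedioate (dimethyl malonate) | COC(=O)CC(=O)OC | starting material
3 | dimethyl 2-[(1S,2R)-2-methyl-3-oxocyclopentyl]propanedioate | O=C1CC[C@H](C(C(=O)OC)C(=O)OC)[C@H]1C | intermediate
4 | 2-[(1S,2R)-2-methyl-3-oxocyclopentyl]propanedioic acid | O=C1CC[C@H](C(C(=O)O)C(=O)O)[C@H]1C | intermediate (not isolated)
5 | 2-[(1R,2R)-2-methyl-3-oxocyclopentyl]acetic acid | O=C1CC[C@H](CC(=O)O)[C@H]1C | intermediate
6 | 2-[(1R,2R)-2-methyl-3-oxocyclopentyl]acetyl azide | O=C1CC[C@H](CC(=O)N=[N+]=[N-])[C@H]1C | intermediate (not isolated)
7 | (2R,3S)-3-(isocyanatomethyl)-2-methylcyclopentan-1-one | O=C1CC[C@H](CN=C=O)[C@H]1C | intermediate (not isolated)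
8 | methyl N-{[(1S,2R)-2-methyl-3-oxocyclopentyl]methyl}carbamate | O=C1CC[C@H](CNC(=O)OC)[C@H]1C | intermediate
9 | methyl N-{[(6R,7S)-6-methyl-1,4-dioxaspiro[4.4]nonan-7-yl]methyl}carbamate | O1CCOC12CC[C@H](CNC(=O)OC)[C@H]2C | intermediate
10 | 3-bromoprop-1-yne | C#CCBr | starting material
11 | methyl N-{[(6R,7S)-6-methyl-1,4-dioxaspiro[4.4]nonan-7-yl]methyl}-N-(prop-2-yn-1-yl)carbamate | O1CCOC12CC[C@H](CN(C(=O)OC)CC#C)[C@H]2C | intermediate
12 | methyl N-{[(1S,2R)-2-methyl-3-oxocyclopentyl]methyl}-N-(prop-2-yn-1-yl)carbamate | O=C1CC[C@H](CN(C(=O)OC)CC#C)[C@H]1C | intermediate
13 | methyl N-({(1S,5R)-5-methyl-4-[(trimethylsilyl)oxy]cyclopent-3-en-1-yl}methyl)-N-(prop-2-yn-1-yl)carbamate | C[Si](C)(C)OC1=CC[C@H](CN(C(=O)OC)CC#C)[C@H]1C | intermediate (not isolated)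
14 | methyl N-{[(1S,5R)-5-methyl-4-oxocyclopent-2-en-1-yl]methyl}-N-(prop-2-yn-1-yl)carbamate | O=C1C=C[C@H](CN(C(=O)OC)CC#C)[C@H]1C | intermediate
15 | ethylzinc C5–C6 enolate of 16 (O-bound ethylzinc on C6; C4a, C7 and C7a as in 16) | CC[Zn]OC1=C[C@H]2[C@H](CN(C(=O)OC)CC2=C)[C@H]1C | intermediate (not isolated)
16 | methyl (4aS,7R,7aS)-7-methyl-4-methylidene-6-oxooctahydro-2H-cyclopenta[c]pyridine-2-carboxylate | O=C1C[C@H]2[C@H](CN(C(=O)OC)CC2=C)[C@H]1C | intermediate
17 | methyl (4S,4aR,7R,7aS)-4,7-dimethyl-6-oxooctahydro-2H-cyclopenta[c]pyridine-2-carboxylate | O=C1C[C@H]2[C@H](CN(C(=O)OC)C[C@H]2C)[C@H]1C | intermediate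
18 | methyl (4S,4aR,6R,7R,7aS)-6-hydroxy-4,7-dimethyloctahydro-2H-cyclopenta[c]pyridine-2-carboxylate (present as its aluminium alkoxide) | O[C@@H]1C[C@H]2[C@H](CN(C(=O)OC)C[C@H]2C)[C@H]1C | intermediate (not isolated)
19 | (4S,4aR,6R,7R,7aS)-2,4,7-trimethyloctahydro-1H-cyclopenta[c]pyridin-6-ol | O[C@@H]1C[C@H]2[C@H](CN(C)C[C@H]2C)[C@H]1C | intermediate
20 | (2E)-3,7-dimethylocta-2,6-dien-1-yl acetate (geranyl acetate) | CC(C)=CCC/C(C)=C/COC(C)=O | starting material
21 | (2E,6E)-8-hydroxy-3,7-dimethylocta-2,6-dien-1-yl acetate | OC/C(C)=C/CC/C(C)=C/COC(C)=O | intermediate
22 | (2E,6E)-2,6-dimethylocta-2,6-diene-1,8-diol | OC/C(C)=C/CC/C(C)=C/CO | intermediate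
23 | (2E,6E)-2,6-dimethylocta-2,6-dienedial | O=C/C(C)=C/CC/C(C)=C/C=O | intermediate
24 | (2E,6E)-2,6-dimethylocta-2,6-dienedioic acid | OC(=O)/C(C)=C/CC/C(C)=C/C(=O)O | intermediate
25 | bis[(4S,4aR,6S,7R,7aS)-2,4,7-trimethyloctahydro-1H-cyclopenta[c]pyridin-6-yl] (2E,6E)-2,6-dimethylocta-2,6-dienedioate | C/C(=C\C(=O)O[C@H]1C[C@H]2[C@H](CN(C)C[C@H]2C)[C@H]1C)CC/C=C(\C)C(=O)O[C@H]1C[C@H]2[C@H](CN(C)C[C@H]2C)[C@H]1C | target

## Step count and least certain steps

Total step count: 15. Longest linear sequence: 11 (steps 1–10 and 15); the diacid arm (steps 11–14) joins at step 15.

**Step 8 (key step).** The most likely failures are ethyl transfer in place of hydrogen transfer, direct nickel-catalysed conjugate ethylation of the enone, and oligomerization of the terminal alkyne at zerovalent nickel before the slower six-membered closure onto a cyclic enone. Fallback: set out from 14 and use a tin-radical enyne cyclization. With Bu3SnH and azobisisobutyronitrile in benzene at 80 °C the stannyl radical adds to the alkyne terminus, the vinyl radical at C4 closes 6-exo onto C4a (cis fusion again enforced by the tether), and the α-keto radical takes up hydrogen. This gives methyl (4aS,7R,7aS)-7-methyl-6-oxo-4-[(tributylstannyl)methylidene]octahydro-2H-cyclopenta[c]pyridine-2-carboxylate F1. Protodestannylation with HCl in CH2Cl2 at 0 °C returns to the route at 16.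

**Step 1.** The risk is insufficient enantioselectivity, because the 2-methyl enone may be bound less tightly in the chiral ion pair than its longer-chain analogues. Fallback: set out from 1 and 2 and run the addition with NaOMe (cat.) in MeOH to give the racemic trans diester F2; hydrolysis and decarboxylation as in step 2 give the racemic acid F3. Classical resolution with enantiopure 1-phenylethan-1-amine (whichever antipode gives the less soluble salt of the required acid) gives the salt F4, and acidification returns to the route at 5.

**Step 7.** The risks are loss of regiocontrol if the enolate equilibrates, interference of the terminal alkyne with divalent palladium or with the zerovalent palladium that forms, and migration of the new double bond into conjugation with the methyl-bearing carbon if the mixture becomes basic. Fallback: set out from 12 and use selenoxide elimination. LiN(SiMe3)2 in THF at −78 °C followed by PhSeCl gives methyl N-{[(1S,2R)-2-methyl-3-oxo-4-(phenylselanyl)cyclopentyl]methyl}-N-(prop-2-yn-1-yl)carbamate F5; oxidation with H2O2 and pyridine in CH2Cl2 at 0 °C and syn-elimination return to the route at 14.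

**Step 9.** The risks are migration of the exocyclic double bond into the ring before reduction and incomplete facial selectivity at C4. Fallback: set out from 16 and set C4 by hydroboration with a bulky borane, which is more sensitive to the steric difference between the faces and cannot isomerize the alkene. 9-Borabicyclo[3.3.1]nonane (9-BBN) in THF, then NaBO3, should give methyl (4S,4aS,7R,7aS)-4-(hydroxymethyl)-7-methyl-6-oxooctahydro-2H-cyclopenta[c]pyridine-2-carboxylate F6. I2, PPh3 and imidazole give the iodide methyl (4S,4aS,7R,7aS)-4-(iodomethyl)-7-methyl-6-oxooctahydro-2H-cyclopenta[c]pyridine-2-carboxylate F7, and radical reduction with Bu3SnH and azobisisobutyronitrile returns to the route at 17.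

**Step 10.** The risk is hydride attack from the concave face, in part or in full, which would give the C6 epimer. Fallback: set out from 17 and 24 and use that epimer with retention. The epimer, (4S,4aR,6S,7R,7aS)-2,4,7-trimethyloctahydro-1H-cyclopenta[c]pyridin-6-ol F8, already has the C6 configuration of the target and is separated from 19 by chromatography. 24 is converted with oxalyl chloride and catalytic DMF into (2E,6E)-2,6-dimethylocta-2,6-dienedioyl dichloride F9, and acylation of F8 (2.1 equiv) with F9 in CH2Cl2 with pyridine and catalytic 4-(dimethylamino)pyridine at 0 °C returns to the route at 25. Both C6 epimers are therefore usable.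

**Step 15.** The risks are elimination of the activated concave alcohol towards the C5–C6 or C6–C7 alkene and stalling after the first esterification, because the second carboxyl group reacts in a more crowded and less soluble intermediate. Fallback: set out from 19 and separate inversion from coupling. A Mitsunobu reaction with 4-nitrobenzoic acid (PPh3, DIAD, THF) gives (4S,4aR,6S,7R,7aS)-2,4,7-trimethyloctahydro-1H-cyclopenta[c]pyridin-6-yl 4-nitrobenzoate F10. Methanolysis with K2CO3 in MeOH gives the inverted alcohol (4S,4aR,6S,7R,7aS)-2,4,7-trimethyloctahydro-1H-cyclopenta[c]pyridin-6-ol F8, which is acylated with (2E,6E)-2,6-dimethylocta-2,6-dienedioyl dichloride F9 as described under step 10, returning to the route at 25.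

## Further compounds

F1 | step 8 | methyl (4aS,7R,7aS)-7-methyl-6-oxo-4-[(tributylstannyl)methylidene]octahydro-2H-cyclopenta[c]pyridine-2-carboxylate (alkene geometry not defined) | O=C1C[C@H]2[C@H](CN(C(=O)OC)CC2=C[Sn](CCCC)(CCCC)CCCC)[C@H]1C
F2 | step 1 | rac-dimethyl 2-[(1S,2R)-2-methyl-3-oxocyclopentyl]propanedioate (racemic trans diester, both enantiomers) | O=C1CC[C@H](C(C(=O)OC)C(=O)OC)[C@H]1C.O=C1CC[C@@H](C(C(=O)OC)C(=O)OC)[C@@H]1C
F3 | step 1 | rac-2-[(1R,2R)-2-methyl-3-oxocyclopentyl]acetic acid (racemic trans acid, both enantiomers) | O=C1CC[C@H](CC(=O)O)[C@H]1C.O=C1CC[C@@H](CC(=O)O)[C@@H]1C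
F4 | step 1 | 1-phenylethan-1-aminium 2-[(1R,2R)-2-methyl-3-oxocyclopentyl]acetate (the SMILES omits the configuration of the enantiopure amine) | O=C1CC[C@H](CC(=O)[O-])[C@H]1C.CC([NH3+])c1ccccc1
F5 | step 7 | methyl N-{[(1S,2R)-2-methyl-3-oxo-4-(phenylselanyl)cyclopentyl]methyl}-N-(prop-2-yn-1-yl)carbamate (configuration at the selenium-bearing carbon not defined) | O=C1C([Se]c2ccccc2)C[C@H](CN(C(=O)OC)CC#C)[C@H]1C
F6 | step 9 | methyl (4S,4aS,7R,7aS)-4-(hydroxymethyl)-7-methyl-6-oxooctahydro-2H-cyclopenta[c]pyridine-2-carboxylate | O=C1C[C@H]2[C@H](CN(C(=O)OC)C[C@H]2CO)[C@H]1C
F7 | step 9 | methyl (4S,4aS,7R,7aS)-4-(iodomethyl)-7-methyl-6-oxooctahydro-2H-cyclopenta[c]pyridine-2-carboxylate | O=C1C[C@H]2[C@H](CN(C(=O)OC)C[C@H]2CI)[C@H]1C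
F8 | step 10 | (4S,4aR,6S,7R,7aS)-2,4,7-trimethyloctahydro-1H-cyclopenta[c]pyridin-6-ol | O[C@H]1C[C@H]2[C@H](CN(C)C[C@H]2C)[C@H]1C
F9 | step 10 | (2E,6E)-2,6-dimethylocta-2,6-dienedioyl dichloride | ClC(=O)/C(C)=C/CC/C(C)=C/C(Cl)=O
F10 | step 15 | (4S,4aR,6S,7R,7aS)-2,4,7-trimethyloctahydro-1H-cyclopenta[c]pyridin-6-yl 4-nitrobenzoate | O=C(O[C@H]1C[C@H]2[C@H](CN(C)C[C@H]2C)[C@H]1C)c1ccc(cc1)[N+](=O)[O-]
A1 | alternative 1 | (4S,4aS,7R,7aS)-2,4,7-trimethylhexahydro-1H-cyclopenta[c]pyridine-3,6(2H,4H)-dione | O=C1C[C@H]2[C@H](CN(C)C(=O)[C@H]2C)[C@H]1C
A2 | alternative 1 | (5S)-1,3-dimethyl-5-(3-oxobutan-2-yl)-5,6-dihydropyridin-2(1H)-one (side-chain stereocentre not defined) | C1=C(C)C(=O)N(C)C[C@@H]1C(C)C(C)=O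
A3 | alternative 2 | methyl (4S,7R,7aR)-4,7-dimethyl-6-oxo-1,3,4,6,7,7a-hexahydro-2H-cyclopenta[c]pyridine-2-carboxylate | O=C1C=C2[C@H](CN(C(=O)OC)C[C@H]2C)[C@H]1C
A4 | alternative 2 | methyl N-[(2E)-but-2-en-1-yl]-N-[(2S)-2-methylbut-3-yn-1-yl]carbamate | C/C=C/CN(C(=O)OC)C[C@H](C#C)C
A5 | alternative 3 | (4S,4aR,7R,7aS)-2,4,7-trimethyloctahydro-6H-cyclopenta[c]pyridin-6-one | O=C1C[C@H]2[C@H](CN(C)C[C@H]2C)[C@H]1C
A6 | alternative 3 | (4S)-2-methyl-4-[(2S)-1-(methylamino)propan-2-yl]cyclopent-2-en-1-ol (carbinol configuration not defined) | CNC[C@H]([C@H]1CC(O)C(C)=C1)C
A7 | alternative 3 | formaldehyde | C=O
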